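Friday's tank is Thursday's run with 9.00 h on average in place of 3.0 h, on the same charge of substrate, so I start from that neighbour and turn the question round: what would have to be true of the numbers for a tank to beat Tuesday's closed flask?

| setting | Friday's | Thursday's | Tuesday's |
|---|---|---|---|
| substrate | 0.80 M | 0.80 M | 0.80 M |
| remark | a single well-mixed tank run continuously and read at steady state, 9.00 h in it on average | a single well-mixed tank run continuously and read at steady state, 3.0 h in it on average | everything together in a closed stirred flask, run for 3.0 h |
| time |  |  | 3.0 h |

- the set-up with the highest share of target in all that became target or isomer of the product, at the outlet or at the end ("none" if the first two lie within 2 percentage points) (Friday's / Thursday's / Tuesday's / none)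
- share of target in all that became target or isomer of the product, at the outlet or at the end, Friday's
- share of target in all that became target or isomer of the product, at the outlet or at the end, Thursday's
- share of target in all that became target or isomer of the product, at the outlet or at the end, Tuesday's

    substrate ⇌ intermediate A (K1 = 2.99, k1 = 8.20 × 10⁻⁵ s⁻¹)
    substrate → intermediate B (k2 = 1.86 × 10⁻⁵ s⁻¹)
    intermediate B → intermediate C (k3 = 3.64 × 10⁻⁵ s⁻¹)
    intermediate C ⇌ target (K4 = 0.40, k4 = 3.65 × 10⁻⁵ s⁻¹)
    target ⇌ isomer of the product (K5 = 0.465, k5 = 6.38 × 10⁻⁵ s⁻¹)

- the stated concentrations are those of everything mixed, before any reaction; amounts are the same in each set-up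
- run time (Tuesday's): 3.0 h

I write the steady balance of the isomer of the product in a tank: what the forward step from target makes equals what falls back plus what leaves. This gives c(isomer)/c(target) as the forward constant times τ, divided by one plus that product over the equilibrium constant. The steps before target do not appear in it. For Thursday's tank, this tank ratio is 0.278, with a denominator of 2.48.

In Tuesday's flask, target has to come from substrate through intermediate B and intermediate C, a chain of 3 steps, so early on it grows as the cube of time and the isomer as the fourth power. My rough ratio is therefore the forward constant times time over 4, or 0.172, a share of 85.3%. For Thursday's tank to beat Tuesday's flask at the same 3.0 h, on this rough ratio, its denominator would have to pass 4, but it stands lower, at the value above. I therefore commit to Tuesday's flask, whose rough ratio is smaller than Thursday's tank ratio.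

The forecast also names Tuesday's: “Little isomer has formed yet”. Its flask figure of 87% stands above my rough share.

| Set-up | Forecast | Simulation |
|---|---|---|
| Friday's | 72.5% | 72.5% |
| Thursday's | 78.3% | 78.3% |
| Tuesday's | 87% | 87.0% |

When Tuesday's flask ended at 3.0 h, substrate still stood at 39.7% of the charge and intermediate B at 10.2%, and the share of target read 87.0%. The tank ratio of 0.278 is a share of 78.3% on Thursday's, where the simulation gives 78.3%; on Friday's the same rule gives 0.380, a share of 72.5%, where the simulation gives 72.5%, and Tuesday's flask, left for 30.0 h, gives 69.6%.

Its constants belong to no real substance, and the outcome is calculated.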